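**Retrosynthetic overview**
1. Target 21 ⇐ acyclic δ-hydroxy-β-diketone dioxinone 17 in one pot: ring C first (acid cyclodehydration, O1–C8a), then ring A (dioxinone → acylketene → 6π benzannulation, C4a–C5); ring B is bought.
2. 17 ⇐ C4–C4a Claisen union of the dianion of keto-dioxinone 14 with (R)-β-hydroxy thioester 9.
3. 9 ⇐ catalytic enantioselective acetate Mukaiyama aldol on aldehyde 4 (sets the only stereocentre, the future C2); 4 ⇐ 3,5-dibromo-4-hydroxybenzaldehyde by silylation and double Stille prenylation.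
4. 14 ⇐ γ-acetylation of 5-prenyl dioxinone 12 ⇐ 5-iodo dioxinone 11 ⇐ 2,2,6-trimethyl-4H-1,3-dioxin-4-one; the prenyl sits next to the future ketene carbon, so ring A can only form as the 6-prenyl isomer.

Assumption: the SMILES encodes the (2R)-flavanone, and (R)-BINOL/Ti(OiPr)4 is taken to direct Re-face addition as it does with benzaldehyde (the equally cheap (S)-ligand would be used if the sense were the reverse).

Abbreviations in names: Ar = 4-[(tert-butyldimethylsilyl)oxy]-3,5-bis(3-methylbut-2-en-1-yl)phenyl; prenyl = 3-methylbut-2-en-1-yl; TBS = tert-butyldimethylsilyl; TMS = trimethylsilyl; TES = triethylsilyl.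

**Route**

Step 1
Reactants: 1 3,5-dibromo-4-hydroxybenzaldehyde
Product: 2 3,5-dibromo-4-[(tert-butyldimethylsilyl)oxy]benzaldehyde
Conditions: TBSCl, imidazole, DMF, rt
Reagents that add atoms: tert-butyldimethylsilyl chloride, CC(C)(C)[Si](C)(C)Cl
Why: Imidazole-mediated silyl ether formation masks the acidic phenol so that it cannot protonate the allylstannane in step 2 or bind titanium in step 4; no stereocentre is involved.

Step 2
Reactants: 2 3,5-dibromo-4-[(tert-butyldimethylsilyl)oxy]benzaldehyde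
Product: 4 4-[(tert-butyldimethylsilyl)oxy]-3,5-bis(3-methylbut-2-en-1-yl)benzaldehyde, via monoprenyl bromide 3 (not isolated)
Conditions: prenyl-SnBu3 (2.6 equiv), Pd(PPh3)4 (8 mol%), PhMe, 110 °C; MeCN/hexane partition to remove tin
Reagents that add atoms: tributyl(3-methylbut-2-en-1-yl)stannane, CCCC[Sn](CCCC)(CCCC)CC=C(C)C
Why: Double Stille cross-coupling of the two aryl bromides, in which reductive elimination at the less hindered allyl terminus gives the linear prenyl groups while the aldehyde and silyl ether are inert to the neutral stannane.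

Step 3
Reactants: 5 S-tert-butyl ethanethioate
Product: 7 1-(tert-butylsulfanyl)-1-[(trimethylsilyl)oxy]ethene, via lithium enolate 6 (not isolated)
Conditions: LiN(iPr)2, THF, −78 °C; Me3SiCl, −78 °C to rt; distil
Reagents that add atoms: chlorotrimethylsilane, C[Si](C)(C)Cl
Why: Kinetic deprotonation of the thioester and O-silylation of its lithium enolate give the silyl ketene thioacetal needed as the Mukaiyama donor.

Step 4
Reactants: 4 4-[(tert-butyldimethylsilyl)oxy]-3,5-bis(3-methylbut-2-en-1-yl)benzaldehyde; 7 1-(tert-butylsulfanyl)-1-[(trimethylsilyl)oxy]ethene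
Product: 9 S-tert-butyl (3R)-3-Ar-3-hydroxypropanethioate, via TMS ether 8 (not isolated)
Conditions: Ti(OiPr)4 (20 mol%), (R)-BINOL (20 mol%), 4 Å MS, Et2O, −20 °C; then PPTS, MeOH, 0 °C
Reagents that add atoms: none
Why: Keck-type catalytic enantioselective Mukaiyama aldol reaction in which the BINOL–titanium Lewis acid exposes the Re face of the aldehyde to the ketene thioacetal and so sets the (R)-carbinol (the future C2), after which methanolysis removes the transferred TMS group and leaves the aryl TBS ether.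

Step 5
Reactants: 10 2,2,6-trimethyl-4H-1,3-dioxin-4-one
Product: 11 5-iodo-2,2,6-trimethyl-4H-1,3-dioxin-4-one
Conditions: NIS, AcOH, rt, dark
Reagents that add atoms: N-iodosuccinimide, O=C1CCC(=O)N1I
Why: Electrophilic iodination at the nucleophilic C5 of the vinylogous carbonate, a known halogenation of this dioxinone.

Step 6
Reactants: 11 5-iodo-2,2,6-trimethyl-4H-1,3-dioxin-4-one
Product: 12 2,2,6-trimethyl-5-(3-methylbut-2-en-1-yl)-4H-1,3-dioxin-4-one
Conditions: prenyl-SnBu3 (1.3 equiv), PdCl2(PhCN)2 (5 mol%), AsPh3 (10 mol%), CuI (copper iodide, 10 mol%), NMP, 50 °C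
Reagents that add atoms: tributyl(3-methylbut-2-en-1-yl)stannane, CCCC[Sn](CCCC)(CCCC)CC=C(C)C
Why: Stille coupling of an α-iodo-enone-type vinyl iodide under the AsPh3/CuI-accelerated conditions used for α-iodoenones, run well below the temperature at which the dioxinone loses acetone and again delivering the linear prenyl group.

Step 7
Reactants: 12 2,2,6-trimethyl-5-(3-methylbut-2-en-1-yl)-4H-1,3-dioxin-4-one
Product: 14 2,2-dimethyl-5-(3-methylbut-2-en-1-yl)-6-(2-oxopropyl)-4H-1,3-dioxin-4-one, via lithium dienolate 13 (not isolated)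
Conditions: LiN(SiMe3)2, THF, −78 °C; MeC(O)N(OMe)Me, −78 to −30 °C; AcOH
Reagents that add atoms: N-methoxy-N-methylacetamide, CC(=O)N(C)OC
Why: γ-Deprotonation gives the dioxinone dienolate, and its Claisen-type C-acylation at the exocyclic carbon by a Weinreb amide stops at the methyl ketone because the chelated adduct only collapses on quench.

Step 8
Reactants: 14 2,2-dimethyl-5-(3-methylbut-2-en-1-yl)-6-(2-oxopropyl)-4H-1,3-dioxin-4-one; 9 S-tert-butyl (3R)-3-Ar-3-hydroxypropanethioate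
Product: 17 6-[(6R)-6-Ar-6-hydroxy-2,4-dioxohexyl]-2,2-dimethyl-5-(3-methylbut-2-en-1-yl)-4H-1,3-dioxin-4-one, via dilithium dianion 15 (not isolated), via lithium alkoxide 16 (not isolated)
Conditions: 14 (2.2 equiv), LiN(iPr)2 (4.4 equiv), THF, −78 °C; add 9 pre-treated with LiN(SiMe3)2 (1.0 equiv), −78 to −40 °C; AcOH, −78 °C; excess 14 recovered
Reagents that add atoms: none
Why: Claisen condensation of a 1,3-dicarbonyl dianion at its terminal carbon (Harris-type acylation, as used for diketo-dioxinones) with the thioester, in which the pre-formed β-alkoxide blocks α-deprotonation and elimination of the acyl donor and the carbinol stereocentre is untouched.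

Step 9
Reactants: 17 6-[(6R)-6-Ar-6-hydroxy-2,4-dioxohexyl]-2,2-dimethyl-5-(3-methylbut-2-en-1-yl)-4H-1,3-dioxin-4-one
Product: 21 (2R)-5,7-dihydroxy-2-[4-hydroxy-3,5-bis(3-methylbut-2-en-1-yl)phenyl]-6-(3-methylbut-2-en-1-yl)-2,3-dihydro-4H-chromen-4-one, via dihydropyranone 18 (not isolated), via acylketene 19 (not isolated), via TBS ether 20 (not isolated)
Conditions: TFA (3 equiv), CH2Cl2, 0 °C, 30 min; evaporate, PhMe azeotrope; PhMe (0.01 M), 110 °C, 2 h; then Bu4NF/AcOH (1:1, 1.5 equiv), THF, 0 °C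
Reagents that add atoms: none
Why: Proposed new method: TFA closes the δ-hydroxy-β-diketone to the 2,3-dihydro-4H-pyran-4-one by hemiketalisation–dehydration (the closure used for Danishefsky-type aldol adducts; the C2–O bond is never broken, so (R) is kept and O1 is locked onto C8a), heating then extrudes acetone from the dioxinone by retro-[4+2] to an α-prenyl acylketene (the Barrett resorcylate trigger) whose C7 enol is a dienylketene (C5=C6–C7=C8–C8a=C4a) that undergoes 6π-electrocyclisation and tautomerises to the phenol as in the last stage of a Danheiser benzannulation, so ring A can only form as the 5,7-dihydroxy-6-prenyl isomer, and buffered fluoride finally cleaves the aryl silyl ether without opening the flavanone; the closest known reaction types are the dioxinone-based biomimetic aromatisations and the Harris Claisen cyclisation of polyketo esters to acylphloroglucinols.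

**Compound list**

1 | 3,5-dibromo-4-hydroxybenzaldehyde | O=Cc1cc(Br)c(O)c(Br)c1 | starting material
2 | 3,5-dibromo-4-[(tert-butyldimethylsilyl)oxy]benzaldehyde | O=Cc1cc(Br)c(O[Si](C)(C)C(C)(C)C)c(Br)c1 | intermediate
3 | 3-bromo-4-[(tert-butyldimethylsilyl)oxy]-5-(3-methylbut-2-en-1-yl)benzaldehyde | O=Cc1cc(Br)c(O[Si](C)(C)C(C)(C)C)c(CC=C(C)C)c1 | intermediate
4 | 4-[(tert-butyldimethylsilyl)oxy]-3,5-bis(3-methylbut-2-en-1-yl)benzaldehyde | O=Cc1cc(CC=C(C)C)c(O[Si](C)(C)C(C)(C)C)c(CC=C(C)C)c1 | intermediate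
5 | S-tert-butyl ethanethioate | CC(=O)SC(C)(C)C | starting material
6 | lithium 1-(tert-butylsulfanyl)ethen-1-olate | [Li+].C=C([O-])SC(C)(C)C | intermediate
7 | 1-(tert-butylsulfanyl)-1-[(trimethylsilyl)oxy]ethene | C=C(O[Si](C)(C)C)SC(C)(C)C | intermediate
8 | S-tert-butyl (3R)-3-Ar-3-[(trimethylsilyl)oxy]propanethioate | CC(C)=CCc1cc([C@H](O[Si](C)(C)C)CC(=O)SC(C)(C)C)cc(CC=C(C)C)c1O[Si](C)(C)C(C)(C)C | intermediate
9 | S-tert-butyl (3R)-3-Ar-3-hydroxypropanethioate | CC(C)=CCc1cc([C@H](O)CC(=O)SC(C)(C)C)cc(CC=C(C)C)c1O[Si](C)(C)C(C)(C)C | intermediate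
10 | 2,2,6-trimethyl-4H-1,3-dioxin-4-one | CC1=CC(=O)OC(C)(C)O1 | starting material
11 | 5-iodo-2,2,6-trimethyl-4H-1,3-dioxin-4-one | CC1=C(I)C(=O)OC(C)(C)O1 | intermediate
12 | 2,2,6-trimethyl-5-(3-methylbut-2-en-1-yl)-4H-1,3-dioxin-4-one | CC1=C(CC=C(C)C)C(=O)OC(C)(C)O1 | intermediate
13 | lithium 2,2-dimethyl-6-methylidene-5-(3-methylbut-2-en-1-yl)-6H-1,3-dioxin-4-olate | [Li+].C=C1OC(C)(C)OC([O-])=C1CC=C(C)C | intermediate
14 | 2,2-dimethyl-5-(3-methylbut-2-en-1-yl)-6-(2-oxopropyl)-4H-1,3-dioxin-4-one | CC(=O)CC1=C(CC=C(C)C)C(=O)OC(C)(C)O1 | intermediate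
15 | dilithium dianion of 14 (terminal enolate plus dioxinone dienolate) | [Li+].[Li+].C=C([O-])C=C1OC(C)(C)OC([O-])=C1CC=C(C)C | intermediate
16 | lithium (1R)-1-Ar-3-(tert-butylsulfanyl)-3-oxopropan-1-olate | [Li+].CC(C)=CCc1cc([C@H]([O-])CC(=O)SC(C)(C)C)cc(CC=C(C)C)c1O[Si](C)(C)C(C)(C)C | intermediate
17 | 6-[(6R)-6-Ar-6-hydroxy-2,4-dioxohexyl]-2,2-dimethyl-5-(3-methylbut-2-en-1-yl)-4H-1,3-dioxin-4-one | CC(C)=CCc1cc([C@H](O)CC(=O)CC(=O)CC2=C(CC=C(C)C)C(=O)OC(C)(C)O2)cc(CC=C(C)C)c1O[Si](C)(C)C(C)(C)C | intermediate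
18 | 6-{[(2R)-2-Ar-4-oxo-3,4-dihydro-2H-pyran-6-yl]methyl}-2,2-dimethyl-5-(3-methylbut-2-en-1-yl)-4H-1,3-dioxin-4-one | CC(C)=CCc1cc([C@H]2CC(=O)C=C(CC3=C(CC=C(C)C)C(=O)OC(C)(C)O3)O2)cc(CC=C(C)C)c1O[Si](C)(C)C(C)(C)C | intermediate
19 | 4-[(2R)-2-Ar-4-oxo-3,4-dihydro-2H-pyran-6-yl]-2-(3-methylbut-2-en-1-yl)-3-oxobut-1-en-1-one (acylketene) | CC(C)=CCc1cc([C@H]2CC(=O)C=C(CC(=O)C(CC=C(C)C)=C=O)O2)cc(CC=C(C)C)c1O[Si](C)(C)C(C)(C)C | intermediate
20 | (2R)-2-Ar-5,7-dihydroxy-6-(3-methylbut-2-en-1-yl)-2,3-dihydro-4H-chromen-4-one | CC(C)=CCc1cc([C@H]2CC(=O)c3c(cc(O)c(CC=C(C)C)c3O)O2)cc(CC=C(C)C)c1O[Si](C)(C)C(C)(C)C | intermediate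
21 | (2R)-5,7-dihydroxy-2-[4-hydroxy-3,5-bis(3-methylbut-2-en-1-yl)phenyl]-6-(3-methylbut-2-en-1-yl)-2,3-dihydro-4H-chromen-4-one | CC(C)=CCc1cc([C@H]2CC(=O)c3c(cc(O)c(CC=C(C)C)c3O)O2)cc(CC=C(C)C)c1O | target

**Totals and risks**

Total steps: 9. Longest linear sequence: 5 (steps 1, 2, 4, 8, 9; equally steps 5, 6, 7, 8, 9).

Most likely to fail, step 9. The thermal stage is untested: the acylketene may oligomerise or be intercepted by the phenols of product already formed, and the acid stage could dehydrate the electron-rich benzylic alcohol. The fallback sets out from 17 and comes back at 20. Only the TFA stage is run and dihydropyranone 18 is isolated. Heating 18 with methanol (PhMe/MeOH 10:1, 110 °C, sealed tube) intercepts ketene 19 as methyl 4-[(2R)-2-Ar-4-oxo-3,4-dihydro-2H-pyran-6-yl]-2-(3-methylbut-2-en-1-yl)-3-oxobutanoate F1. F1 is then closed in a separate ionic step, a base-mediated intramolecular Claisen (Dieckmann-type) condensation with aromatisation (DBU, MeCN, 0 °C, short contact to protect C2), giving 20, which is desilylated as in the last stage of step 9.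

Second, step 8. The dianion may deprotonate rather than acylate, or the dioxinone dianion may decompose before the thioester is consumed. The fallback sets out from 9 and comes back at 18, replacing the Claisen by aldol addition and oxidation. 9 is silylated (Et3SiCl, imidazole) to S-tert-butyl (3R)-3-Ar-3-[(triethylsilyl)oxy]propanethioate F2. F2 is reduced (iBu2AlH, CH2Cl2, −78 °C) to (3R)-3-Ar-3-[(triethylsilyl)oxy]propanal F3. Aldehydes react with dianion 15 far faster than thioesters, giving the β-hydroxy ketone 6-[(6R)-6-Ar-4-hydroxy-2-oxo-6-(triethylsilyloxy)hexyl]-2,2-dimethyl-5-(3-methylbut-2-en-1-yl)-4H-1,3-dioxin-4-one F4 (epimers at the new carbinol). Dess–Martin oxidation gives the 1,3-diketone 6-[(6R)-6-Ar-2,4-dioxo-6-(triethylsilyloxy)hexyl]-2,2-dimethyl-5-(3-methylbut-2-en-1-yl)-4H-1,3-dioxin-4-one F5, and the TFA stage of step 9 removes the TES group and closes ring C to 18.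

Third, step 4. The 4-silyloxy-3,5-dialkyl aldehyde is electron-rich, so rate and enantioselectivity of the titanium-catalysed aldol may fall short of what a single enantiomer needs. The fallback sets out from 4 and comes back at 9, moving stereocontrol from C–C bond formation to ketone reduction. Lithium enolate 6 adds to 4 (THF, −78 °C) to give racemic S-tert-butyl 3-Ar-3-hydroxypropanethioate F6. Dess–Martin oxidation gives S-tert-butyl 3-Ar-3-oxopropanethioate F7. Noyori–Ikariya transfer hydrogenation (RuCl(p-cymene)[(R,R)-TsNCH(Ph)CH(Ph)NH2] 1 mol%, HCO2H/Et3N 5:2, rt) then reduces the aryl ketone to the (R)-alcohol 9; the aryl group is recognised as in acetophenone reductions, and the prenyl groups and thioester are untouched.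

**Further compounds**

F1 | step 9 | methyl 4-[(2R)-2-Ar-4-oxo-3,4-dihydro-2H-pyran-6-yl]-2-(3-methylbut-2-en-1-yl)-3-oxobutanoate | CC(C)=CCc1cc([C@H]2CC(=O)C=C(CC(=O)C(CC=C(C)C)C(=O)OC)O2)cc(CC=C(C)C)c1O[Si](C)(C)C(C)(C)C
F2 | step 8 | S-tert-butyl (3R)-3-Ar-3-[(triethylsilyl)oxy]propanethioate | CC(C)=CCc1cc([C@H](O[Si](CC)(CC)CC)CC(=O)SC(C)(C)C)cc(CC=C(C)C)c1O[Si](C)(C)C(C)(C)C
F3 | step 8 | (3R)-3-Ar-3-[(triethylsilyl)oxy]propanal | CC(C)=CCc1cc([C@H](O[Si](CC)(CC)CC)CC=O)cc(CC=C(C)C)c1O[Si](C)(C)C(C)(C)C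
F4 | step 8 | 6-[(6R)-6-Ar-4-hydroxy-2-oxo-6-(triethylsilyloxy)hexyl]-2,2-dimethyl-5-(3-methylbut-2-en-1-yl)-4H-1,3-dioxin-4-one | CC(C)=CCc1cc([C@H](O[Si](CC)(CC)CC)CC(O)CC(=O)CC2=C(CC=C(C)C)C(=O)OC(C)(C)O2)cc(CC=C(C)C)c1O[Si](C)(C)C(C)(C)C
F5 | step 8 | 6-[(6R)-6-Ar-2,4-dioxo-6-(triethylsilyloxy)hexyl]-2,2-dimethyl-5-(3-methylbut-2-en-1-yl)-4H-1,3-dioxin-4-one | CC(C)=CCc1cc([C@H](O[Si](CC)(CC)CC)CC(=O)CC(=O)CC2=C(CC=C(C)C)C(=O)OC(C)(C)O2)cc(CC=C(C)C)c1O[Si](C)(C)C(C)(C)C
F6 | step 4 | S-tert-butyl 3-Ar-3-hydroxypropanethioate (racemic) | CC(C)=CCc1cc(C(O)CC(=O)SC(C)(C)C)cc(CC=C(C)C)c1O[Si](C)(C)C(C)(C)C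
F7 | step 4 | S-tert-butyl 3-Ar-3-oxopropanethioate | CC(C)=CCc1cc(C(=O)CC(=O)SC(C)(C)C)cc(CC=C(C)C)c1O[Si](C)(C)C(C)(C)C
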